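**Assumption:** the (R,R) lithium amide in step 4 is taken as the enantiomer that gives the configuration drawn (otherwise the (S,S) amide is used); in step 8 the sense of induction is to be established on the first run; locants follow the spiro[5.5]undecane numbering of the target throughout (ring B = C1–C5, spiro atom = C6, ring A = C7–C11).

## Retrosynthetic overview

1. Mailiohydrin 21 ⇐ C9 ketone 20 (hydride reduction) ⇐ conjugated 7-methyl enone 18 (deconjugation to the exocyclic methylene).
2. Key disconnection, C3–O: the C3(OH)CHBr2 unit of 18 ⇐ ring-B 1-bromo-1,3-diene 17 + Br+/H2O (catalyst-controlled bromohydroxylation); the diene ⇐ ring-B enone 11 by Wittig bromomethylenation.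
3. Ring A functionality ⇐ dimedone vinylogous ester (methyl addition with carbonyl transposition, then α′-bromination at C10).
4. Spiro stereocentre C6 ⇐ achiral spiro diketone 9, by enantiotopic-group-selective deprotonation and dehydrogenation.
5. Ring order: ring A is dimedone; ring B is closed onto it by Diels–Alder reaction of exo-methylene enone 6 with 2-silyloxybutadiene 7.

## Route

Step 1
Reactants: 1 dimedone (5,5-dimethylcyclohexane-1,3-dione); 2 2-methylpropan-1-ol
Product: 3 5,5-dimethyl-3-(2-methylpropoxy)cyclohex-2-en-1-one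
Conditions: TsOH·H2O (cat.), toluene, reflux, Dean–Stark
Reagents that add atoms: none
Why: Acid-catalysed enol etherification of the 1,3-diketone (vinylogous ester formation) driven by azeotropic removal of water; no stereocentre.

Step 2
Reactants: 3
Product: 6 5,5-dimethyl-6-methylidene-3-(2-methylpropoxy)cyclohex-2-en-1-one, via Mannich base 4 (not isolated), via ammonium iodide 5 (not isolated)
Conditions: LiN(i-Pr)2, THF, −78 °C; Eschenmoser's salt, −78 → 23 °C; MeI, 23 °C; K2CO3, H2O/CH2Cl2, 23 °C
Reagents that add atoms: Eschenmoser's salt (N,N-dimethylmethyleneiminium iodide), C=[N+](C)C.[I-]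
Why: The kinetic α′-lithium enolate (C6 is the only α′ position) undergoes Mannich aminomethylation, and quaternisation followed by Hofmann-type elimination gives the exo-methylene enone; no stereocentre.

Step 3
Reactants: 6; 7 2-(trimethylsilyloxy)buta-1,3-diene
Product: 9 11,11-dimethyl-9-(2-methylpropoxy)spiro[5.5]undec-8-ene-3,7-dione, via racemic silyl enol ether adduct 8 (not isolated)
Conditions: toluene, BHT, 150 °C, sealed tube; then 1 M HCl, THF, 0 °C
Reagents that add atoms: none
Why: Normal-demand Diels–Alder reaction of the 1,1-disubstituted enone with the 2-silyloxydiene ("para" regiochemistry) builds ring B and the quaternary carbon, and hydrolysis of the silyl enol ether makes ring B symmetric, so C6 is not yet a stereocentre.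

Step 4
Reactants: 9
Product: 11 (6R)-11,11-dimethyl-9-(2-methylpropoxy)spiro[5.5]undeca-1,8-diene-3,7-dione, via silyl enol ether 10 (not isolated)
Conditions: (R,R)-bis(1-phenylethyl)amine, n-BuLi, LiCl, Me3SiCl, THF, −100 °C; then Pd(OAc)2 (10 mol %), O2, DMSO, 25 °C
Reagents that add atoms: none
Why: Enantiotopic-group-selective deprotonation of the ring-B ketone by the chiral lithium amide (ring B chair locked with the CMe2 arm equatorial; in situ silyl quench) followed by Saegusa–Ito dehydrogenation places the C1=C2 bond in one of the two enantiotopic arms and thereby sets C6.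

Step 5
Reactants: 11; 12 (bromomethyl)triphenylphosphonium bromide
Product: 13 (6R)-3-(bromomethylidene)-11,11-dimethyl-9-(2-methylpropoxy)spiro[5.5]undeca-1,8-dien-7-one (E/Z mixture at C3=CHBr)
Conditions: NaN(SiMe3)2, THF, −78 °C; then 11, −78 → 23 °C
Reagents that add atoms: none
Why: Wittig bromomethylenation occurs at the ring-B enone carbonyl only, because the hindered vinylogous ester carbonyl of ring A is inert to the ylide; both olefin isomers converge in step 8.

Step 6
Reactants: 13
Product: 15 (6R)-3-(bromomethylidene)-7,11,11-trimethylspiro[5.5]undeca-1,7-dien-9-one, via methyl carbinol 14 (not isolated)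
Conditions: MeLi, CeCl3, THF, −78 °C; then 1 M HCl, 0 → 23 °C
Reagents that add atoms: methyllithium, [Li]C
Why: 1,2-Addition of the organocerium reagent to the vinylogous ester carbonyl and acid-mediated Stork–Danheiser transposition (loss of isobutanol) give the 7-methyl-7-en-9-one; C6 is untouched.

Step 7
Reactants: 15
Product: 17 (6S,10S)-10-bromo-3-(bromomethylidene)-7,11,11-trimethylspiro[5.5]undeca-1,7-dien-9-one, via silyl dienol ether 16 (not isolated)
Conditions: LiN(i-Pr)2, THF, −78 °C; Me3SiCl; then NBS, THF, −78 → 0 °C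
Reagents that add atoms: N-bromosuccinimide, O=C1CCC(=O)N1Br
Why: Kinetic α′-enolisation (cross-conjugated silyl dienol ether) and electrophilic bromination put bromine on C10 only; the C10 centre is epimerisable through the enol and settles as the equatorial (10S) bromide cis to the C1 arm, the arrangement found in elatol-type ring A.

Step 8
Reactants: 17
Product: 18 (3R,6S,10S)-10-bromo-3-(dibromomethyl)-3-hydroxy-7,11,11-trimethylspiro[5.5]undeca-1,7-dien-9-one
Conditions: NBS (1.1 equiv), (DHQD)2PHAL or (DHQ)2PHAL (10 mol %, pseudoenantiomer giving the (3R) product), camphorsulfonic acid (10 mol %, matched enantiomer), MeCN/H2O 10:1, −30 °C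
Reagents that add atoms: N-bromosuccinimide, O=C1CCC(=O)N1Br; water, O
Why: Proposed new method: the cinchona-bound bromenium ion transfers Br+ to the bromine-bearing terminus C15 of the 1-bromo-1,3-diene (this gives the tertiary allylic, bromine-bridged cation at C3, whereas C1 is neopentylic), and water in the catalyst pocket opens the bridged ion at C3 anti to bromine, which forms the C3–O bond and the CHBr2 group and sets C3 (R) under catalyst control for both olefin isomers because C15 ends up non-stereogenic, while the electron-poor enone and α-bromoketone of ring A do not react with Br+; the closest known reaction type is the cinchona-alkaloid-catalysed asymmetric bromohydroxylation of simple alkenes with N-bromoamides and water, which has not been shown on vinyl bromides or 1-bromodienes.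

Step 9
Reactants: 18
Product: 20 (3R,6S,10S)-10-bromo-3-(dibromomethyl)-3-hydroxy-11,11-dimethyl-7-methylidenespiro[5.5]undec-1-en-9-one, via bis-silyl dienol ether 19 (not isolated)
Conditions: Me3SiOTf, i-Pr2NEt, CH2Cl2, −20 → 0 °C; then Bu4NF, AcOH, THF, −40 °C
Reagents that add atoms: none
Why: Soft enolisation with a hindered base removes an unhindered C7-methyl proton (the neopentylic C10–H is shielded) to give the linear silyl dienol ether, and buffered fluoride releases the dienol, which is protonated kinetically at the α-carbon C8 (deconjugative protonation) to leave the exocyclic methylene; the amine keeps C10 at its equatorial (10S) configuration.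

Step 10
Reactants: 20
Product: 21 mailiohydrin, (3R,6S,9R,10S)-10-bromo-3-(dibromomethyl)-11,11-dimethyl-7-methylidenespiro[5.5]undec-1-ene-3,9-diol
Conditions: i-Bu2AlH (3 equiv), CH2Cl2, −78 °C; potassium sodium tartrate work-up
Reagents that add atoms: none
Why: Ketone reduction by a bulky aluminium hydride; axial approach to C9 is blocked by the axial C11 methyl, so hydride enters equatorially and gives the axial (9R) alcohol cis to the equatorial bromide, and the C–Br bonds survive at −78 °C.

## Compound list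

1 | dimedone (5,5-dimethylcyclohexane-1,3-dione) | O=C1CC(=O)CC(C)(C)C1 | starting material
2 | 2-methylpropan-1-ol | CC(C)CO | starting material
3 | 5,5-dimethyl-3-(2-methylpropoxy)cyclohex-2-en-1-one | O=C1C=C(OCC(C)C)CC(C)(C)C1 | intermediate
4 | 6-[(dimethylamino)methyl]-5,5-dimethyl-3-(2-methylpropoxy)cyclohex-2-en-1-one (racemic Mannich base) | O=C1C=C(OCC(C)C)CC(C)(C)C1CN(C)C | intermediate
5 | {[6,6-dimethyl-4-(2-methylpropoxy)-2-oxocyclohex-3-en-1-yl]methyl}trimethylammonium iodide (racemic) | O=C1C=C(OCC(C)C)CC(C)(C)C1C[N+](C)(C)C.[I-] | intermediate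
6 | 5,5-dimethyl-6-methylidene-3-(2-methylpropoxy)cyclohex-2-en-1-one | O=C1C=C(OCC(C)C)CC(C)(C)C1=C | intermediate
7 | 2-(trimethylsilyloxy)buta-1,3-diene | C=CC(=C)O[Si](C)(C)C | starting material
8 | racemic 11,11-dimethyl-9-(2-methylpropoxy)-3-(trimethylsilyloxy)spiro[5.5]undeca-2,8-dien-7-one | O=C1C=C(OCC(C)C)CC(C)(C)C12CC=C(O[Si](C)(C)C)CC2 | intermediate
9 | 11,11-dimethyl-9-(2-methylpropoxy)spiro[5.5]undec-8-ene-3,7-dione (achiral) | O=C1C=C(OCC(C)C)CC(C)(C)C12CCC(=O)CC2 | intermediate
10 | (6R)-11,11-dimethyl-9-(2-methylpropoxy)-3-(trimethylsilyloxy)spiro[5.5]undeca-2,8-dien-7-one | O=C1C=C(OCC(C)C)CC(C)(C)[C@@]12CC=C(O[Si](C)(C)C)CC2 | intermediate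
11 | (6R)-11,11-dimethyl-9-(2-methylpropoxy)spiro[5.5]undeca-1,8-diene-3,7-dione | O=C1C=C(OCC(C)C)CC(C)(C)[C@@]12C=CC(=O)CC2 | intermediate
12 | (bromomethyl)triphenylphosphonium bromide | BrC[P+](c1ccccc1)(c1ccccc1)c1ccccc1.[Br-] | starting material
13 | (6R)-3-(bromomethylidene)-11,11-dimethyl-9-(2-methylpropoxy)spiro[5.5]undeca-1,8-dien-7-one (E/Z mixture) | O=C1C=C(OCC(C)C)CC(C)(C)[C@@]12C=CC(=CBr)CC2 | intermediate
14 | (6R)-3-(bromomethylidene)-7,11,11-trimethyl-9-(2-methylpropoxy)spiro[5.5]undeca-1,8-dien-7-ol (C7 epimers) | CC1(O)C=C(OCC(C)C)CC(C)(C)[C@@]12C=CC(=CBr)CC2 | intermediate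
15 | (6R)-3-(bromomethylidene)-7,11,11-trimethylspiro[5.5]undeca-1,7-dien-9-one | CC1=CC(=O)CC(C)(C)[C@@]12C=CC(=CBr)CC2 | intermediate
16 | (6S)-3-(bromomethylidene)-7,11,11-trimethyl-9-(trimethylsilyloxy)spiro[5.5]undeca-1,7,9-triene (same spatial arrangement at C6 as 15) | CC1=CC(O[Si](C)(C)C)=CC(C)(C)[C@@]12C=CC(=CBr)CC2 | intermediate
17 | (6S,10S)-10-bromo-3-(bromomethylidene)-7,11,11-trimethylspiro[5.5]undeca-1,7-dien-9-one | CC1=CC(=O)[C@@H](Br)C(C)(C)[C@@]12C=CC(=CBr)CC2 | intermediate
18 | (3R,6S,10S)-10-bromo-3-(dibromomethyl)-3-hydroxy-7,11,11-trimethylspiro[5.5]undeca-1,7-dien-9-one | CC1=CC(=O)[C@@H](Br)C(C)(C)[C@@]12C=C[C@@](O)(C(Br)Br)CC2 | intermediate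
19 | (3R,6S,10S)-10-bromo-3-(dibromomethyl)-11,11-dimethyl-7-methylidene-3,9-bis(trimethylsilyloxy)spiro[5.5]undeca-1,8-diene | C=C1C=C(O[Si](C)(C)C)[C@@H](Br)C(C)(C)[C@@]12C=C[C@@](O[Si](C)(C)C)(C(Br)Br)CC2 | intermediate
20 | (3R,6S,10S)-10-bromo-3-(dibromomethyl)-3-hydroxy-11,11-dimethyl-7-methylidenespiro[5.5]undec-1-en-9-one | C=C1CC(=O)[C@@H](Br)C(C)(C)[C@@]12C=C[C@@](O)(C(Br)Br)CC2 | intermediate
21 | mailiohydrin, (3R,6S,9R,10S)-10-bromo-3-(dibromomethyl)-11,11-dimethyl-7-methylidenespiro[5.5]undec-1-ene-3,9-diol | C=C1C[C@@H](O)[C@@H](Br)C(C)(C)[C@@]12C=C[C@@](O)(C(Br)Br)CC2 | target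

## Step count and risks

Total step count: 10. Longest linear sequence: 10 steps (1 → 21).

The three steps most likely to fail:

**Step 8 (the proposed bromohydroxylation).** Br+ may attack elsewhere or the face selectivity at C3 may be low. The fallback uses known chemistry, sets out from 11 and comes back at 18. Dibromomethyllithium (CH2Br2, LiN(i-Pr)2, THF, −90 °C, AcOH quench) adds 1,2 to the ring-B ketone of 11, a known addition to ketones. It gives (3R,6R)-3-(dibromomethyl)-3-hydroxy-11,11-dimethyl-9-(2-methylpropoxy)spiro[5.5]undeca-1,8-dien-7-one F3 after chromatographic removal of the 3S epimer. Excess MeLi/CeCl3 at −78 °C then gives (3R,6R)-3-(dibromomethyl)-7,11,11-trimethyl-9-(2-methylpropoxy)spiro[5.5]undeca-1,8-diene-3,7-diol F4. Aqueous HCl converts this into (3R,6R)-3-(dibromomethyl)-3-hydroxy-7,11,11-trimethylspiro[5.5]undeca-1,7-dien-9-one F5. α′-Bromination with phenyltrimethylammonium tribromide (THF, 0 °C) returns to 18.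

**Step 9 (deconjugation).** The amine may instead remove the C10 proton, which only regenerates 18. The fallback sets out from 18 and comes back at 21. Isopropenyl acetate/TsOH (80 °C) gives the thermodynamic linear dienol acetate and also acetylates the C3 hydroxyl, which yields (3R,6S,10S)-10-bromo-3-(dibromomethyl)-11,11-dimethyl-7-methylidenespiro[5.5]undeca-1,8-diene-3,9-diyl diacetate F6. NaBH4 in EtOH/THF (0 °C) cleaves the enol acetate; the dienolate is protonated at C8 and the β,γ-unsaturated ketone is reduced in the same flask (classical dienol acetate/borohydride deconjugative reduction). This gives mailiohydrin 3-acetate, (3R,6S,9R,10S)-10-bromo-3-(dibromomethyl)-9-hydroxy-11,11-dimethyl-7-methylidenespiro[5.5]undec-1-en-3-yl acetate F7. i-Bu2AlH (−78 °C) removes the tertiary acetate and returns to 21.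

**Step 4 (desymmetrisation).** The enantiomeric excess on this spiro ketone may be insufficient. The fallback sets out from 6 and comes back at 11. The stereocentre is set in the cycloaddition instead: 6 reacts with 2-(triisopropylsilyloxy)buta-1,3-diene F1 (from methyl vinyl ketone, i-Pr3SiOTf and Et3N) under a confined chiral imidodiphosphorimidate Brønsted acid (CH2Cl2, −60 °C). This gives (6R)-11,11-dimethyl-9-(2-methylpropoxy)-3-(triisopropylsilyloxy)spiro[5.5]undeca-2,8-dien-7-one F2. Saegusa–Ito oxidation (Pd(OAc)2, O2, DMSO) returns to 11.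

## Further compounds

F1 | step 4 | 2-(triisopropylsilyloxy)buta-1,3-diene | C=CC(=C)O[Si](C(C)C)(C(C)C)C(C)C
F2 | step 4 | (6R)-11,11-dimethyl-9-(2-methylpropoxy)-3-(triisopropylsilyloxy)spiro[5.5]undeca-2,8-dien-7-one | O=C1C=C(OCC(C)C)CC(C)(C)[C@@]12CC=C(O[Si](C(C)C)(C(C)C)C(C)C)CC2
F3 | step 8 | (3R,6R)-3-(dibromomethyl)-3-hydroxy-11,11-dimethyl-9-(2-methylpropoxy)spiro[5.5]undeca-1,8-dien-7-one | O=C1C=C(OCC(C)C)CC(C)(C)[C@@]12C=C[C@@](O)(C(Br)Br)CC2
F4 | step 8 | (3R,6R)-3-(dibromomethyl)-7,11,11-trimethyl-9-(2-methylpropoxy)spiro[5.5]undeca-1,8-diene-3,7-diol (C7 epimers) | CC1(O)C=C(OCC(C)C)CC(C)(C)[C@@]12C=C[C@@](O)(C(Br)Br)CC2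
F5 | step 8 | (3R,6R)-3-(dibromomethyl)-3-hydroxy-7,11,11-trimethylspiro[5.5]undeca-1,7-dien-9-one | CC1=CC(=O)CC(C)(C)[C@@]12C=C[C@@](O)(C(Br)Br)CC2
F6 | step 9 | (3R,6S,10S)-10-bromo-3-(dibromomethyl)-11,11-dimethyl-7-methylidenespiro[5.5]undeca-1,8-diene-3,9-diyl diacetate | C=C1C=C(OC(C)=O)[C@@H](Br)C(C)(C)[C@@]12C=C[C@@](OC(C)=O)(C(Br)Br)CC2
F7 | step 9 | (3R,6S,9R,10S)-10-bromo-3-(dibromomethyl)-9-hydroxy-11,11-dimethyl-7-methylidenespiro[5.5]undec-1-en-3-yl acetate | C=C1C[C@@H](O)[C@@H](Br)C(C)(C)[C@@]12C=C[C@@](OC(C)=O)(C(Br)Br)CC2
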